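Ring A, the non-aromatic 6,6-dimethylcyclohexa-2,4-dienone whose oxygens sit on C1, C3 and C5 beside the quaternary C6(CH3)2, is disconnected to a cyclobutenone and an ynol ether. Heating 3-ethoxy-4,4-dimethylcyclobutenone with ethoxyacetylene should open the four-membered ring, add the alkyne by [2+2] and expand the resulting vinylcyclobutenone by 6π-electrocyclisation onto the Me2C terminus. One operation thus grows the four-membered ring by two carbons and delivers the complete filicinic acid ring. Butyrylation and two Mannich-base (quinone methide) couplings then attach the butyrylphloroglucinol ring B and the O-methylated ring C through the two CH2 bridges.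

Key step: step 2

Remark: the target as drawn has no stereocentre and is achiral, so no stereocontrol is required; ring A is numbered C1 (ring C=O), C2 (butanoyl), C3 (OH), C4 (CH2 bridge), C5 (OH), C6 (CMe2).

Step 1
Reactants: 1 isobutyryl chloride; 2 ethoxyacetylene
Product: 4 3-ethoxy-4,4-dimethylcyclobut-2-en-1-one, via dimethylketene 3 (not isolated)
Conditions: Et3N, Et2O, 0 °C to rt
Reagents that add atoms: none
Why: Et3N dehydrochlorinates 1 to dimethylketene, whose electrophilic central carbon adds to the nucleophilic CH terminus of the ynol ether in a regioselective ketene–alkyne [2+2] cycloaddition, the standard entry to 3-alkoxycyclobutenones; no stereocentre is formed.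

Step 2
Reactants: 4 3-ethoxy-4,4-dimethylcyclobut-2-en-1-one; 2 ethoxyacetylene (excess, added in portions)
Product: 9 filicinic acid, via vinylketene 5 (not isolated), via vinylcyclobutenone 6 (not isolated), via dienylketene 7 (not isolated), via diethoxydienone 8 (not isolated)
Conditions: PhMe, sealed tube, 110 °C; then 2 M HCl, THF, 50 °C
Reagents that add atoms: water, O
Why: Thermal conrotatory 4π ring opening of 4 gives vinylketene 5, whose ketene carbon adds to the CH terminus of ethoxyacetylene in a [2+2] cycloaddition to give vinylcyclobutenone 6; a second 4π ring opening gives dienylketene 7, and disrotatory 6π-electrocyclisation joins the ketene carbon to the (CH3)2C terminus to give dienone 8, so that the four-membered ring of 4 is enlarged by the two alkyne carbons. The closest known reaction type is the Danheiser annulation of cyclobutenones with alkoxyacetylenes, stopped here at the 2,4-cyclohexadienone because the quaternary C6 cannot enolise to a phenol. Ring closures: the transient four-membered ring of 6 by ketene–alkyne [2+2] cycloaddition, and the six-membered ring A by 6π-electrocyclic closure (C1–C6 bond). No stereocentre is created in 8 or 9; the single stereocentre of 6 is racemic and is destroyed on ring opening. The step needs the head-to-tail regiochemistry of the [2+2] that places oxygen on C1, C3 and C5, which the polarity of ketene (electrophilic carbonyl carbon) and ynol ether (nucleophilic CH) secures, and it needs the cis-dienylketene, into which reversible ring opening of 6 funnels because only this isomer cyclises. Aqueous acid in the same flask hydrolyses the two vinylogous ester groups of 8, and the acidic 9 is separated from neutral by-products by bicarbonate extraction.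

Step 3
Reactants: 9 filicinic acid; 10 butyryl chloride
Product: 11 butyrylfilicinic acid (2-butanoyl-3,5-dihydroxy-6,6-dimethylcyclohexa-2,4-dien-1-one)
Conditions: AlCl3, PhNO2, rt to 60 °C; then ice/HCl
Reagents that add atoms: none
Why: Friedel–Crafts C-acylation of the enolised trione at its nucleophilic ring CH (C2 and C4 are equivalent in symmetrical 9), after which the β-triketone formed is deactivated against a second acylation.

Step 4
Reactants: 12 phloroglucinol; 10 butyryl chloride
Product: 13 1-(2,4,6-trihydroxyphenyl)butan-1-one
Conditions: AlCl3, CH2Cl2/MeNO2, 0 °C to 40 °C; then ice/HCl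
Reagents that add atoms: none
Why: Friedel–Crafts monoacylation of phloroglucinol, whose three ring positions are equivalent and whose product is deactivated by the chelated acyl group.

Step 5
Reactants: 11 butyrylfilicinic acid; 13 1-(2,4,6-trihydroxyphenyl)butan-1-one
Product: 16 2-butanoyl-4-[(3-butanoyl-2,4,6-trihydroxyphenyl)methyl]-3,5-dihydroxy-6,6-dimethylcyclohexa-2,4-dien-1-one, via Mannich base 14 (not isolated), via methide 15 (not isolated)
Conditions: CH2(NMe2)2, CH2Cl2, 0 °C to rt, evaporate; then 13 (3 equiv), 1,4-dioxane, 80 °C
Reagents that add atoms: bis(dimethylamino)methane, CN(C)CN(C)C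
Why: Mannich aminomethylation of the only free ring carbon of the acidic triketone 11 (C4), then loss of dimethylamine to methide 15 and Friedel–Crafts-type conjugate addition of 13 through one of its two equivalent free positions, the excess of 13 suppressing double alkylation.

Step 6
Reactants: 17 2-methylbenzene-1,3,5-triol; 10 butyryl chloride
Product: 18 1-(2,4,6-trihydroxy-3-methylphenyl)butan-1-one
Conditions: AlCl3, CH2Cl2/MeNO2, 0 °C to 40 °C; then ice/HCl
Reagents that add atoms: none
Why: Friedel–Crafts monoacylation, unambiguous because the two free ring positions of 17 are equivalent.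

Step 7
Reactants: 18 1-(2,4,6-trihydroxy-3-methylphenyl)butan-1-one
Product: 19 1-[2-hydroxy-4,6-bis(methoxymethoxy)-3-methylphenyl]butan-1-one
Conditions: MOMCl (2.1 equiv), i-Pr2NEt, CH2Cl2, 0 °C
Reagents that add atoms: chloromethyl methyl ether (MOMCl), COCCl
Why: Kinetic O-alkylation in which the non-chelated 4-OH reacts first and, of the two chelated ortho hydroxyls, the 6-OH flanked by H should react faster than the 2-OH buttressed by the C-methyl group, which leaves only the 2-OH free.

Step 8
Reactants: 19 1-[2-hydroxy-4,6-bis(methoxymethoxy)-3-methylphenyl]butan-1-one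
Product: 20 1-[2-methoxy-4,6-bis(methoxymethoxy)-3-methylphenyl]butan-1-one
Conditions: MeI, K2CO3, DMF, 40 °C
Reagents that add atoms: iodomethane (MeI), CI
Why: Williamson O-methylation of the remaining hindered, hydrogen-bonded phenol, under which the MOM acetals are stable and the ketone is not enolised by carbonate.

Step 9
Reactants: 20 1-[2-methoxy-4,6-bis(methoxymethoxy)-3-methylphenyl]butan-1-one
Product: 21 1-(4,6-dihydroxy-2-methoxy-3-methylphenyl)butan-1-one
Conditions: conc. HCl (cat.), MeOH, 50 °C
Reagents that add atoms: none
Why: Acid-catalysed acetal exchange removes both MOM groups as dimethoxymethane, the excess methanol capturing the formaldehyde equivalent before it can bridge two electron-rich rings, while the aryl methyl ether and the ketone are untouched.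

Step 10
Reactants: 21 1-(4,6-dihydroxy-2-methoxy-3-methylphenyl)butan-1-one; 16 2-butanoyl-4-[(3-butanoyl-2,4,6-trihydroxyphenyl)methyl]-3,5-dihydroxy-6,6-dimethylcyclohexa-2,4-dien-1-one
Product: 24 Filixsaure (target), via Mannich base 22 (not isolated), via quinone methide 23 (not isolated)
Conditions: CH2(NMe2)2, 1,4-dioxane, 60 °C, evaporate; then 16 (0.8 equiv), 1,4-dioxane, 90 °C
Reagents that add atoms: bis(dimethylamino)methane, CN(C)CN(C)C
Why: Mannich aminomethylation of the single free ring position of 21 (between its two hydroxyls), thermal loss of dimethylamine to ortho-quinone methide 23 and Friedel–Crafts-type addition of the only remaining aromatic CH of 16 (ring B), followed by rearomatisation, should give the achiral target.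

Compound list
1 | isobutyryl chloride | CC(C)C(=O)Cl | starting material
2 | ethoxyacetylene | CCOC#C | starting material
3 | dimethylketene (formed in situ) | CC(C)=C=O | intermediate
4 | 3-ethoxy-4,4-dimethylcyclobut-2-en-1-one | CCOC1=CC(=O)C1(C)C | intermediate
5 | 3-ethoxy-4-methylpenta-1,3-dien-1-one (vinylketene, formed in situ) | CCOC(C=C=O)=C(C)C | intermediate
6 | racemic 3-ethoxy-4-(1-ethoxy-2-methylprop-1-en-1-yl)cyclobut-2-en-1-one (formed in situ) | CCOC1=CC(=O)C1C(OCC)=C(C)C | intermediate
7 | (3E)-3,5-diethoxy-6-methylhepta-1,3,5-trien-1-one (dienylketene, formed in situ) | O=C=C/C(OCC)=C\C(OCC)=C(C)C | intermediate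
8 | 3,5-diethoxy-6,6-dimethylcyclohexa-2,4-dien-1-one (formed in situ) | O=C1C=C(OCC)C=C(OCC)C1(C)C | intermediate
9 | filicinic acid (3,5-dihydroxy-6,6-dimethylcyclohexa-2,4-dien-1-one) | CC1(C)C(=O)C=C(O)C=C1O | intermediate
10 | butyryl chloride | CCCC(=O)Cl | starting material
11 | butyrylfilicinic acid (2-butanoyl-3,5-dihydroxy-6,6-dimethylcyclohexa-2,4-dien-1-one) | CCCC(=O)C1=C(O)C=C(O)C(C)(C)C1=O | intermediate
12 | phloroglucinol | Oc1cc(O)cc(O)c1 | starting material
13 | 1-(2,4,6-trihydroxyphenyl)butan-1-one | CCCC(=O)c1c(O)cc(O)cc1O | intermediate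
14 | 2-butanoyl-4-[(dimethylamino)methyl]-3,5-dihydroxy-6,6-dimethylcyclohexa-2,4-dien-1-one (formed in situ) | CCCC(=O)C1=C(O)C(CN(C)C)=C(O)C(C)(C)C1=O | intermediate
15 | 2-butanoyl-3-hydroxy-6,6-dimethyl-4-methylidenecyclohex-2-ene-1,5-dione (formed in situ) | CCCC(=O)C1=C(O)C(=C)C(=O)C(C)(C)C1=O | intermediate
16 | 2-butanoyl-4-[(3-butanoyl-2,4,6-trihydroxyphenyl)methyl]-3,5-dihydroxy-6,6-dimethylcyclohexa-2,4-dien-1-one | CCCC(=O)C1=C(O)C(Cc2c(O)cc(O)c(C(=O)CCC)c2O)=C(O)C(C)(C)C1=O | intermediate
17 | 2-methylbenzene-1,3,5-triol | Cc1c(O)cc(O)cc1O | starting material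
18 | 1-(2,4,6-trihydroxy-3-methylphenyl)butan-1-one | CCCC(=O)c1c(O)cc(O)c(C)c1O | intermediate
19 | 1-[2-hydroxy-4,6-bis(methoxymethoxy)-3-methylphenyl]butan-1-one | CCCC(=O)c1c(OCOC)cc(OCOC)c(C)c1O | intermediate
20 | 1-[2-methoxy-4,6-bis(methoxymethoxy)-3-methylphenyl]butan-1-one | CCCC(=O)c1c(OCOC)cc(OCOC)c(C)c1OC | intermediate
21 | 1-(4,6-dihydroxy-2-methoxy-3-methylphenyl)butan-1-one | CCCC(=O)c1c(O)cc(O)c(C)c1OC | intermediate
22 | 1-{3-[(dimethylamino)methyl]-2,4-dihydroxy-6-methoxy-5-methylphenyl}butan-1-one (formed in situ) | CCCC(=O)c1c(O)c(CN(C)C)c(O)c(C)c1OC | intermediate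
23 | 4-butanoyl-5-hydroxy-3-methoxy-2-methyl-6-methylidenecyclohexa-2,4-dien-1-one (formed in situ) | CCCC(=O)C1=C(O)C(=C)C(=O)C(C)=C1OC | intermediate
24 | Filixsaure: 2-butanoyl-4-({3-butanoyl-5-[(3-butanoyl-2,6-dihydroxy-4-methoxy-5-methylphenyl)methyl]-2,4,6-trihydroxyphenyl}methyl)-3,5-dihydroxy-6,6-dimethylcyclohexa-2,4-dien-1-one | CCCC(=O)C1=C(O)C(Cc2c(O)c(Cc3c(O)c(C)c(OC)c(C(=O)CCC)c3O)c(O)c(C(=O)CCC)c2O)=C(O)C(C)(C)C1=O | target

Total step count: 10
Longest linear sequence: 5 steps (1, 2, 3, 5, 10; equally 6, 7, 8, 9, 10)

Steps most likely to fail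

Step 2. The four-electron ring opening of the 4,4-disubstituted, vinylogous-ester cyclobutenone may need a temperature at which ethoxyacetylene fragments to ketene and ethene. The vinylketene may also dimerise, or be diverted by a 1,5-hydrogen shift from its cis methyl group, before it meets the alkyne. The fallback generates the same vinylketene cold from an open-chain acid chloride, so that only the easy ring opening of the vinylcyclobutenone remains thermal and the six-membered ring still arises from the four-membered one. It sets out from 2 and from commercial ethyl 4-methyl-3-oxopentanoate (CCOC(=O)CC(=O)C(C)C, in place of 1 and 4) and comes back to the route at 5. Triethyl orthoformate with catalytic H2SO4 in EtOH should give ethyl (2E)-3-ethoxy-4-methylpent-2-enoate F1. Saponification (NaOH, aqueous EtOH, then HCl) should give (2E)-3-ethoxy-4-methylpent-2-enoic acid F2, and oxalyl chloride with catalytic DMF should give (2E)-3-ethoxy-4-methylpent-2-enoyl chloride F3. Et3N in CH2Cl2 at 0 °C in the presence of 2 should effect 1,4-dehydrochlorination of F3 to 5, which is trapped as 6. Warming to 60–80 °C and the acid work-up of step 2 then lead through 7 and 8 to 9.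

Step 10. At the temperature needed to expel dimethylamine from the phenolic Mannich base, the methylene bridge already present in 16 may ionise and exchange (retro-Friedel–Crafts methide transfer), scrambling the rings into symmetrical dimers and trimers. The quinone methide may also dimerise. The fallback inverts the order of bridge formation, so that the last bond made is the one that forms under the mildest conditions. It sets out from 21, 13 and 11 and comes back at 24. Mannich base 22, made from 21 as in step 10, is heated with 13 (3 equiv) in dioxane to give 1-{3-[(3-butanoyl-2,6-dihydroxy-4-methoxy-5-methylphenyl)methyl]-2,4,6-trihydroxyphenyl}butan-1-one F4. F4 is then stirred at room temperature with Mannich base 14 (made from 11 as in step 5), whose β-triketone core should lose dimethylamine without heating, so that the single free position of ring B in F4 adds to 15 and gives 24.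

Step 7. The second alkylation may discriminate poorly between the two chelated ortho hydroxyls, or may run on to the tris-ether, giving regioisomeric mixtures that carry through to an isomer of 21. The fallback selects the oxygen by chelation-assisted dealkylation instead of by alkylation rate. It sets out from 18 and comes back at 21. Exhaustive benzylation (BnBr, K2CO3, DMF, 60 °C) gives 1-[2,4,6-tris(benzyloxy)-3-methylphenyl]butan-1-one F5. BCl3 (1 equiv, CH2Cl2, −78 °C) should remove, through the boron chelate with the ketone, the benzyl group on the ortho oxygen that is twisted out of the ring plane by its two flanking substituents, giving 1-[4,6-bis(benzyloxy)-2-hydroxy-3-methylphenyl]butan-1-one F6. Methylation (MeI, K2CO3, DMF) gives 1-[4,6-bis(benzyloxy)-2-methoxy-3-methylphenyl]butan-1-one F7, and hydrogenolysis (H2, Pd/C, EtOAc) gives 21.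

Further compounds
F1 | step 2 | ethyl (2E)-3-ethoxy-4-methylpent-2-enoate | CCOC(=O)/C=C(/OCC)C(C)C
F2 | step 2 | (2E)-3-ethoxy-4-methylpent-2-enoic acid | OC(=O)/C=C(/OCC)C(C)C
F3 | step 2 | (2E)-3-ethoxy-4-methylpent-2-enoyl chloride | ClC(=O)/C=C(/OCC)C(C)C
F4 | step 10 | 1-{3-[(3-butanoyl-2,6-dihydroxy-4-methoxy-5-methylphenyl)methyl]-2,4,6-trihydroxyphenyl}butan-1-one | CCCC(=O)c1c(O)cc(O)c(Cc2c(O)c(C)c(OC)c(C(=O)CCC)c2O)c1O
F5 | step 7 | 1-[2,4,6-tris(benzyloxy)-3-methylphenyl]butan-1-one | CCCC(=O)c1c(OCc2ccccc2)cc(OCc2ccccc2)c(C)c1OCc3ccccc3
F6 | step 7 | 1-[4,6-bis(benzyloxy)-2-hydroxy-3-methylphenyl]butan-1-one | CCCC(=O)c1c(OCc2ccccc2)cc(OCc2ccccc2)c(C)c1O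
F7 | step 7 | 1-[4,6-bis(benzyloxy)-2-methoxy-3-methylphenyl]butan-1-one | CCCC(=O)c1c(OCc2ccccc2)cc(OCc2ccccc2)c(C)c1OC
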